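**Retrosynthetic overview** (drimane numbering: ring A = C1–C5/C10, ring B = C5–C10, C11 on C9, C12 on C8)
1. Target 24 ⇒ 6α-alcohol 23 ⇒ β,γ-epoxy dialdehyde 22 (E1cB opening of a 6α,7α-epoxide by the C8 enolate) ⇒ octalin aldehyde 16, by α-face oxidation at C9 (Rubottom) and at C6=C7.
2. Enabling feature: in ring B, C6(OAc)–C7=C8(C12HO) beside C9(OH)(C11HO) is a disguised C6=C7 cyclohexene. Its C8 and C9 carry vicinal one-carbon branches, and C1–C4 of ring A bridge C10 and C5 exactly as the tether of a 2,8,10-trienal does.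
3. 16 ⇒ acyclic trienal 15 by an intramolecular Diels–Alder reaction (bonds C5–C10 and C8–C9). Rings A and B close together in this one step, and no carbocycle is formed afterwards (only two transient oxiranes).
4. 15 ⇒ aldehyde 5 (from cyano aldehyde 1 and phosphonocrotonate 2) plus alkenyl iodide 9 (from but-2-yn-1-ol 6). The only stereocentre of 15 (C1) comes from a CBS reduction and relays to C5 and C10, then to C9 and C6.

Key step: step 11

Remark: the SMILES is read as 1β,6α-diacetoxy-9α-hydroxy with 5α-H and 10β-CH3 (1R,5S,6S,9S,10R in drimane numbering), so the C6 acetate is equatorial and cis to the 9-OH. Compounds 1, 2 and 6 are taken as catalogue chemicals.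

**Step 1**
Reactants: 1 4,4-dimethyl-5-oxopentanenitrile; 2 triethyl (E)-4-phosphonocrotonate
Product: 3 ethyl (2E,4E)-8-cyano-6,6-dimethylocta-2,4-dienoate
Conditions: LiHMDS, THF, −78 → 0 °C
Reagents that add atoms: none
Why: Vinylogous Horner–Wadsworth–Emmons olefination of a non-enolisable aldehyde; the stabilised phosphonate anion leaves the nitrile alone and should give the E,E-dienoate (future C5=C6 and C7=C8).

**Step 2**
Reactants: 3 ethyl (2E,4E)-8-cyano-6,6-dimethylocta-2,4-dienoate
Product: 4 (5E,7E)-9-hydroxy-4,4-dimethylnona-5,7-dienal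
Conditions: DIBAL-H (4 equiv), CH2Cl2, −78 °C; aq. Rochelle salt, then dilute tartaric acid, 0 °C
Reagents that add atoms: water, O
Why: DIBAL-H reduction takes the dienoate 1,2 to the dienol and stops the nitrile at the N-aluminoimine, which hydrolyses to the aldehyde (future C1) only on work-up.

**Step 3**
Reactants: 4 (5E,7E)-9-hydroxy-4,4-dimethylnona-5,7-dienal
Product: 5 (5E,7E)-9-(tert-butyldimethylsilyloxy)-4,4-dimethylnona-5,7-dienal
Conditions: TBSCl, imidazole, CH2Cl2, 0 °C → rt
Reagents that add atoms: tert-butyldimethylsilyl chloride, CC(C)(C)[Si](C)(C)Cl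
Why: Standard silylation of the primary alcohol; the aldehyde is inert and the TBS group is chosen to last until step 15.

**Step 4**
Reactants: 6 but-2-yn-1-ol
Product: 7 1-(triethylsilyloxy)but-2-yne
Conditions: TESCl, imidazole, CH2Cl2, 0 °C
Reagents that add atoms: triethylsilyl chloride, CC[Si](Cl)(CC)CC
Why: Standard silylation; the TES ether is the group that step 10 turns directly into the aldehyde in the presence of the TBS ether.

**Step 5**
Reactants: 7 1-(triethylsilyloxy)but-2-yne
Product: 9 (E)-3-iodobut-2-enyl triethylsilyl ether, via alkenylzirconocene chloride 8 (not isolated)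
Conditions: Cp2Zr(H)Cl, THF, rt; I2, −78 → 0 °C
Reagents that add atoms: iodine, II
Why: Syn-hydrozirconation with zirconium on the alkyne carbon remote from the bulky CH2OSiEt3 group, then iodinolysis with retention, should give the E iodide (CH3 cis to CH2O).

**Step 6**
Reactants: 9 (E)-3-iodobut-2-enyl triethylsilyl ether; 5 (5E,7E)-9-(tert-butyldimethylsilyloxy)-4,4-dimethylnona-5,7-dienal
Product: 11 racemic (2E,8E,10E)-12-(tert-butyldimethylsilyloxy)-3,7,7-trimethyl-1-(triethylsilyloxy)dodeca-2,8,10-trien-4-ol, via alkenyllithium 10 (not isolated)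
Conditions: t-BuLi (2 equiv), Et2O, −78 °C; then 5, −78 °C; H2O
Reagents that add atoms: none
Why: Iodine–lithium exchange with retention of alkene geometry and 1,2-addition to the aldehyde form C1–C10; the carbinol configuration is irrelevant because step 7 erases it.

**Step 7**
Reactants: 11 racemic trienol
Product: 12 (2E,8E,10E)-12-(tert-butyldimethylsilyloxy)-3,7,7-trimethyl-1-(triethylsilyloxy)dodeca-2,8,10-trien-4-one
Conditions: Dess–Martin periodinane, pyridine, CH2Cl2, 0 °C
Reagents that add atoms: none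
Why: Buffered Dess–Martin oxidation of the allylic alcohol; the trisubstituted enone should be too hindered a dienophile to cyclise at or below room temperature if it is used promptly.

**Step 8**
Reactants: 12 trienone
Product: 13 (2E,4R,8E,10E)-12-(tert-butyldimethylsilyloxy)-3,7,7-trimethyl-1-(triethylsilyloxy)dodeca-2,8,10-trien-4-ol
Conditions: (S)-2-methyl-CBS-oxazaborolidine (20 mol%), catecholborane, toluene, −78 °C
Reagents that add atoms: none
Why: Corey–Bakshi–Shibata reduction with the α-methylalkenyl group as the large and the CH2 chain as the small substituent, so the (S)-catalyst should give the (R)-carbinol (C1); catecholborane at −78 °C leaves the diene alone.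

**Step 9**
Reactants: 13 (4R)-trienol
Product: 14 (2E,4R,8E,10E)-12-(tert-butyldimethylsilyloxy)-3,7,7-trimethyl-1-(triethylsilyloxy)dodeca-2,8,10-trien-4-yl acetate
Conditions: Ac2O, pyridine, DMAP (cat.), CH2Cl2, 0 °C → rt
Reagents that add atoms: acetic anhydride, CC(=O)OC(C)=O
Why: DMAP-catalysed acetylation installs the C1 acetate of the target early, which later also prevents lactol formation between O1 and C11.

**Step 10**
Reactants: 14 (4R)-acetate
Product: 15 (2E,4R,8E,10E)-4-acetoxy-12-(tert-butyldimethylsilyloxy)-3,7,7-trimethyldodeca-2,8,10-trienal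
Conditions: (COCl)2, DMSO, CH2Cl2, −78 → −40 °C; Et3N, −78 → 0 °C
Reagents that add atoms: none
Why: Swern oxidation applied directly to a primary triethylsilyl ether (oxidative desilylation), a known process that leaves primary TBS ethers, acetates and dienes untouched and gives the E-enal.

**Step 11**
Reactants: 15 (2E,4R,8E,10E)-trienal
Product: 16 1β-acetoxy-12-(tert-butyldimethylsilyloxy)drim-6-en-11-al (trans-fused; 5α-H, 8α-H, 9α-H, 10β-CH3)
Conditions: Me2AlCl (2.5 equiv), CH2Cl2, −78 → −20 °C
Reagents that add atoms: none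
Why: Type 1 intramolecular Diels–Alder reaction: Me2AlCl binds the formyl oxygen (the excess is taken up by the acetate) and lowers the LUMO of C9=C10, and the s-cis C5=C6–C7=C8 diene adds suprafacially in a concerted but asynchronous [4+2] event that forms C5–C10 and C8–C9; the closest known reaction type is the alkylaluminium chloride-promoted cyclisation of (2E,8E,10E)-undeca-2,8,10-trienals to trans-fused octalin carbaldehydes. Ring A closes in the fused mode as the six-membered tether ring (C10–C1–C2–C3–C4–C5, chair-like, favoured by the C4 gem-dimethyl group), and ring B closes as the new cyclohexene with its double bond at C6=C7. Because the enal is E, formyl and 10-methyl lie on the same side, so the formyl-endo transition state reinforced by the Lewis acid sets 10-CH3 anti to 5-H (trans-decalin), and the E,E-diene then places C11 on C9 and C12 on C8 on the β face (C9 is re-set and C8 erased later). The absolute sense at C5 and C10 comes from C1: on the chair-like tether the acetoxy group should sit pseudo-equatorial and anti to the forming C5–C10 bond (Felkin-type alignment, no syn-axial contact with 3-H and 5-H), which corresponds to 1β-OAc/10β-CH3. The step needs endo over exo selectivity and one π-face of the dienophile, secured by the Lewis acid-bound formyl group and the C1 stereocentre; regiochemistry is fixed by the four-atom tether, and Me2AlCl also scavenges protons, which protects the dienylic silyl ether.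

**Step 12**
Reactants: 16 octalin aldehyde
Product: 17 1β-acetoxy-12-(tert-butyldimethylsilyloxy)-11-(triethylsilyloxy)drima-6,9(11)-diene (E enol ether, OSiEt3 away from C10)
Conditions: TESOTf, Et3N, CH2Cl2, 0 °C
Reagents that add atoms: triethylsilyl triflate, CC[Si](CC)(CC)OS(=O)(=O)C(F)(F)F
Why: Soft enolisation of the aldehyde, which has a single α-hydrogen (axial 9α-H), gives the silyl enol ether; the acetate is far less prone to silylation.

**Step 13**
Reactants: 17 silyl enol ether
Product: 19 1β-acetoxy-6α,7α-epoxy-12-(tert-butyldimethylsilyloxy)-9α-(triethylsilyloxy)driman-11-al, via bis-epoxide 18 (not isolated)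
Conditions: DMDO (2.5 equiv), acetone–CH2Cl2, −40 → 0 °C; then SiO2, CH2Cl2, rt
Reagents that add atoms: dimethyldioxirane, CC1(C)OO1
Why: Rubottom oxidation and alkene epoxidation in one pot; 10β-CH3, 4β-CH3 and the 8β-CH2OTBS group shield the β face, so both oxygens should arrive from the α face (setting C9 and C6), and silyl migration in the silyloxy-oxirane unveils the 9α-silyloxy aldehyde under neutral conditions that spare the formyl group.

**Step 14**
Reactants: 19 epoxy aldehyde
Product: 20 1β-acetoxy-6α,7α-epoxy-12-(tert-butyldimethylsilyloxy)-9α-(triethylsilyloxy)driman-11-ol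
Conditions: NaBH4, MeOH, 0 °C
Reagents that add atoms: none
Why: Chemoselective borohydride reduction of the aldehyde, so that a free C12 alcohol never meets a C11 aldehyde (lactol, then lactone); any 9-O to 11-O silyl shift is harmless because both silyl groups leave in step 15.

**Step 15**
Reactants: 20 epoxy alcohol
Product: 21 1β-acetoxy-6α,7α-epoxydrimane-9α,11,12-triol
Conditions: TBAF, AcOH (1:1), THF, 0 °C → rt
Reagents that add atoms: none
Why: Buffered fluoride desilylation removes the TBS and TES groups while the acetate and the epoxide persist; the equatorial C11 arm cannot reach the back side of C7 in the rigid trans-decalin.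

**Step 16**
Reactants: 21 epoxy triol
Product: 23 1β-acetoxy-6α,9α-dihydroxydrim-7-ene-11,12-dial, via epoxy dialdehyde 22 (not isolated)
Conditions: (COCl)2, DMSO, CH2Cl2, −78 °C; Et3N, −78 °C → rt
Reagents that add atoms: none
Why: Double Swern oxidation activates both primary carbinols before base is added and leaves the tertiary 9-OH alone; the amine then deprotonates C8–H of the β,γ-epoxy aldehyde, and E1cB cleavage of C7–O gives the C7=C8 enal with the oxygen retained on C6 in its α configuration.

**Step 17**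
Reactants: 23 dihydroxy dialdehyde
Product: 24 1β,6α-diacetoxy-9α-hydroxydrim-7-ene-11,12-dial
Conditions: Ac2O, pyridine, DMAP (cat.), CH2Cl2, 0 °C
Reagents that add atoms: acetic anhydride, CC(=O)OC(C)=O
Why: DMAP-catalysed acetylation of the equatorial secondary allylic 6α-OH; the tertiary 9α-OH next to quaternary C10 should not react, and no C9–H is left for 1,4-elimination of the new acetate.

**Compound list**
1 | 4,4-dimethyl-5-oxopentanenitrile | N#CCCC(C)(C)C=O | starting material
2 | triethyl (E)-4-phosphonocrotonate | CCOC(=O)/C=C/CP(=O)(OCC)OCC | starting material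
3 | ethyl (2E,4E)-8-cyano-6,6-dimethylocta-2,4-dienoate | CCOC(=O)/C=C/C=C/C(C)(C)CCC#N | intermediate
4 | (5E,7E)-9-hydroxy-4,4-dimethylnona-5,7-dienal | O=CCCC(C)(C)/C=C/C=C/CO | intermediate
5 | (5E,7E)-9-(tert-butyldimethylsilyloxy)-4,4-dimethylnona-5,7-dienal | O=CCCC(C)(C)/C=C/C=C/CO[Si](C)(C)C(C)(C)C | intermediate
6 | but-2-yn-1-ol | CC#CCO | starting material
7 | 1-(triethylsilyloxy)but-2-yne | CC#CCO[Si](CC)(CC)CC | intermediate
8 | (E)-alkenylzirconocene chloride (Zr on the methyl-bearing carbon) | C/C(=C\CO[Si](CC)(CC)CC)[Zr](Cl)(C1C=CC=C1)C1C=CC=C1 | intermediate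
9 | (E)-3-iodobut-2-enyl triethylsilyl ether | C/C(I)=C\CO[Si](CC)(CC)CC | intermediate
10 | (E)-alkenyllithium from 9 | C/C([Li])=C\CO[Si](CC)(CC)CC | intermediate
11 | racemic (2E,8E,10E)-12-(TBSO)-3,7,7-trimethyl-1-(TESO)dodeca-2,8,10-trien-4-ol | CC[Si](CC)(CC)OC/C=C(\C)C(O)CCC(C)(C)/C=C/C=C/CO[Si](C)(C)C(C)(C)C | intermediate
12 | (2E,8E,10E)-12-(TBSO)-3,7,7-trimethyl-1-(TESO)dodeca-2,8,10-trien-4-one | CC[Si](CC)(CC)OC/C=C(\C)C(=O)CCC(C)(C)/C=C/C=C/CO[Si](C)(C)C(C)(C)C | intermediate
13 | (2E,4R,8E,10E)-trien-4-ol | CC[Si](CC)(CC)OC/C=C(\C)[C@H](O)CCC(C)(C)/C=C/C=C/CO[Si](C)(C)C(C)(C)C | intermediate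
14 | (2E,4R,8E,10E)-trien-4-yl acetate | CC[Si](CC)(CC)OC/C=C(\C)[C@H](OC(C)=O)CCC(C)(C)/C=C/C=C/CO[Si](C)(C)C(C)(C)C | intermediate
15 | (2E,4R,8E,10E)-4-acetoxy-12-(TBSO)-3,7,7-trimethyldodeca-2,8,10-trienal | O=C/C=C(\C)[C@H](OC(C)=O)CCC(C)(C)/C=C/C=C/CO[Si](C)(C)C(C)(C)C | intermediate
16 | 1β-acetoxy-12-(TBSO)drim-6-en-11-al (5α-H, 8α-H, 9α-H, 10β-CH3) | C1=C[C@H](CO[Si](C)(C)C(C)(C)C)[C@H](C=O)[C@@]2(C)[C@H](OC(C)=O)CCC(C)(C)[C@H]12 | intermediate
17 | 1β-acetoxy-12-(TBSO)-11-(TESO)drima-6,9(11)-diene, E enol ether | C1=C[C@H](CO[Si](C)(C)C(C)(C)C)/C(=C\O[Si](CC)(CC)CC)[C@@]2(C)[C@H](OC(C)=O)CCC(C)(C)[C@H]12 | intermediate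
18 | 6α,7α:9α,11-bis-epoxide of 17 | O1[C@H]2[C@@H]1[C@H](CO[Si](C)(C)C(C)(C)C)[C@@]3(O[C@@H]3O[Si](CC)(CC)CC)[C@@]4(C)[C@H](OC(C)=O)CCC(C)(C)[C@H]24 | intermediate
19 | 1β-acetoxy-6α,7α-epoxy-12-(TBSO)-9α-(TESO)driman-11-al | O1[C@H]2[C@@H]1[C@H](CO[Si](C)(C)C(C)(C)C)[C@](O[Si](CC)(CC)CC)(C=O)[C@@]3(C)[C@H](OC(C)=O)CCC(C)(C)[C@H]23 | intermediate
20 | 1β-acetoxy-6α,7α-epoxy-12-(TBSO)-9α-(TESO)driman-11-ol | O1[C@H]2[C@@H]1[C@H](CO[Si](C)(C)C(C)(C)C)[C@](O[Si](CC)(CC)CC)(CO)[C@@]3(C)[C@H](OC(C)=O)CCC(C)(C)[C@H]23 | intermediate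
21 | 1β-acetoxy-6α,7α-epoxydrimane-9α,11,12-triol | O1[C@H]2[C@@H]1[C@H](CO)[C@](O)(CO)[C@@]3(C)[C@H](OC(C)=O)CCC(C)(C)[C@H]23 | intermediate
22 | 1β-acetoxy-6α,7α-epoxy-9α-hydroxydrimane-11,12-dial | O1[C@H]2[C@@H]1[C@H](C=O)[C@](O)(C=O)[C@@]3(C)[C@H](OC(C)=O)CCC(C)(C)[C@H]23 | intermediate
23 | 1β-acetoxy-6α,9α-dihydroxydrim-7-ene-11,12-dial | O[C@H]1C=C(C=O)[C@](O)(C=O)[C@@]2(C)[C@H](OC(C)=O)CCC(C)(C)[C@H]12 | intermediate
24 | 1β,6α-diacetoxy-9α-hydroxydrim-7-ene-11,12-dial | CC(=O)O[C@H]1C=C(C=O)[C@](O)(C=O)[C@@]2(C)[C@H](OC(C)=O)CCC(C)(C)[C@H]12 | target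

**Totals**
Total step count: 17. Longest linear sequence: 15 (steps 1–3 and 6–17).

**Steps most likely to fail**

Step 11. The C5–C10 bond joins a neopentyl diene terminus to a fully substituted dienophile carbon, so the cycloaddition may be slow. On warming, exo closure to the cis-decalin, attack on the other dienophile face, or ionisation of the dienylic silyl ether by the excess Lewis acid may compete.
The fallback changes the activation from a neutral aluminium complex to a cationic dienophile (ionic Diels–Alder reaction). It sets out from 15 and returns at 16. Compound 15 is treated with 1,2-bis(trimethylsilyloxy)ethane and catalytic TMSOTf at −78 °C to give the trienal ethylene acetal F1. Catalytic TMSOTf or TfOH then opens the acetal reversibly to an allyl oxocarbenium ion. This ion is a much stronger dienophile, needs no excess Lewis acid, and should cyclise at low temperature through the same endo, chair-tether array to the octalin ethylene acetal F2. PPTS in wet acetone then releases 16 with the TBS ether intact.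

Step 13. Two oxidations share one pot. The second epoxidation may lose facial selectivity once an oxygen substituent crowds the α face at C9. The aldehyde may be over-oxidised, or the silyloxy-oxirane may collapse by an α-ketol shift.
The fallback separates the two events and uses an anionic hydroxylation followed by a hydroxyl-directed epoxidation. It sets out from 16 and returns at 21. KHMDS (1 equiv, −78 °C) and then a Davis N-sulfonyloxaziridine hydroxylate the aldehyde enolate from the α face to give the 9α-hydroxy aldehyde F3. VO(acac)2/t-BuOOH, directed by the homoallylic 9α-OH, delivers the 6α,7α-epoxide F4. NaBH4 gives the epoxy 9α,11-diol F5, and TBAF/AcOH gives 21.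

Step 16. The 6-alkoxide set free by the epoxide opening may be oxidised or thiomethylated by residual activated DMSO. Partly oxidised material may close to lactols. The α-hydroxy aldehyde may suffer α-ketol rearrangement, or the C1 acetyl group may migrate under the basic conditions.
The fallback oxidises the two carbinols one at a time and places the C6 acetate before the α-hydroxy aldehyde is unveiled. It sets out from 21 and returns at 24. 2,2-Dimethoxypropane/PPTS masks the 1,2-diol as the 9α,11-acetonide F6. Dess–Martin oxidation of the free C12 alcohol followed by Et3N opens the epoxide to the 6α-hydroxy enal acetonide F7. Ac2O/pyridine gives the 6α-acetate F8. Aqueous acetic acid removes the acetonide to give the 9α,11-diol enal F9. A Parikh–Doering oxidation of the remaining primary alcohol then gives 24.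

**Further compounds**
F1 | step 11 | ethylene acetal of trienal 15 (2E,4R,8E,10E) | O1CCOC1/C=C(\C)[C@H](OC(C)=O)CCC(C)(C)/C=C/C=C/CO[Si](C)(C)C(C)(C)C
F2 | step 11 | ethylene acetal of octalin aldehyde 16 | C1=C[C@H](CO[Si](C)(C)C(C)(C)C)[C@H](C3OCCO3)[C@@]2(C)[C@H](OC(C)=O)CCC(C)(C)[C@H]12
F3 | step 13 | 1β-acetoxy-9α-hydroxy-12-(TBSO)drim-6-en-11-al | C1=C[C@H](CO[Si](C)(C)C(C)(C)C)[C@](O)(C=O)[C@@]2(C)[C@H](OC(C)=O)CCC(C)(C)[C@H]12
F4 | step 13 | 1β-acetoxy-6α,7α-epoxy-9α-hydroxy-12-(TBSO)driman-11-al | O1[C@H]2[C@@H]1[C@H](CO[Si](C)(C)C(C)(C)C)[C@](O)(C=O)[C@@]3(C)[C@H](OC(C)=O)CCC(C)(C)[C@H]23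
F5 | step 13 | 1β-acetoxy-6α,7α-epoxy-12-(TBSO)drimane-9α,11-diol | O1[C@H]2[C@@H]1[C@H](CO[Si](C)(C)C(C)(C)C)[C@](O)(CO)[C@@]3(C)[C@H](OC(C)=O)CCC(C)(C)[C@H]23
F6 | step 16 | 9α,11-O-isopropylidene derivative of triol 21 | O1[C@H]2[C@@H]1[C@H](CO)[C@@]3(OC(C)(C)OC3)[C@@]4(C)[C@H](OC(C)=O)CCC(C)(C)[C@H]24
F7 | step 16 | 1β-acetoxy-6α-hydroxy-9α,11-(isopropylidenedioxy)drim-7-en-12-al | O[C@H]1C=C(C=O)[C@@]3(OC(C)(C)OC3)[C@@]2(C)[C@H](OC(C)=O)CCC(C)(C)[C@H]12
F8 | step 16 | 1β,6α-diacetoxy-9α,11-(isopropylidenedioxy)drim-7-en-12-al | CC(=O)O[C@H]1C=C(C=O)[C@@]3(OC(C)(C)OC3)[C@@]2(C)[C@H](OC(C)=O)CCC(C)(C)[C@H]12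
F9 | step 16 | 1β,6α-diacetoxy-9α,11-dihydroxydrim-7-en-12-al | CC(=O)O[C@H]1C=C(C=O)[C@](O)(CO)[C@@]2(C)[C@H](OC(C)=O)CCC(C)(C)[C@H]12
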